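**Plan**
- Retrosynthetic cuts: first the aryl–C(=O) bond of the (S)-2-methylbutanoyl group on the central ring; then, in each outer ring, the C(CH3)–C(OMe) bond and the C(butanoyl)–C(OH) bond; last the two ArCH2–CH bonds of the arms.
- Enabling feature: each outer benzene ring is a 2 + 4 carbon assembly. The adjacent ring carbons bearing butanoyl and OMe are the CH=C(OMe)2 carbons of 1,1-dimethoxyhex-1-en-3-one. The other four (C–OH, C–CH2Ar, C–OH, C–CH3) are C1–C4 of a 2-substituted methyl 3-oxopentanoate, whose C5 becomes the ring methyl.
- Forward order: phloroglucinol gives the tribenzylated 2,4-dialdehyde, then the two keto ester arms, then the bis(1-methoxy-1,3-bis(silyloxy)diene); both outer rings are closed in one operation. The central ring is present from the start.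
- Endgame: O-benzylation, acylation of the single free CH of the central ring, global hydrogenolysis.
- Stereochemistry: the only stereocentre is bought as (S)-2-methylbutanoic acid and attached in the last-but-one step without base; all other stereo-elements on the way are transient.

Key step: step 7

Remark: compounds 6–9 and 12 are mixtures of alkene isomers, diastereomers or tautomers and are drawn without descriptors, because all of these elements disappear when the outer rings aromatise.

**Route**

Step 1
Reactants: 1 phloroglucinol
Product: 3 diformylphloroglucinol (2,4,6-trihydroxybenzene-1,3-dicarbaldehyde), via bis(iminium) dichloride 2 (not isolated)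
Conditions: POCl3 (2.2 equiv), DMF, 1,4-dioxane, 0 → 20 °C; then H2O, 20 °C
Reagents that add atoms: N,N-dimethylformamide CN(C)C=O (formyl carbons); water O (formyl oxygens)
Why: Vilsmeier–Haack formylation: the very electron-rich triol is attacked twice by the chloroiminium ion, each iminium group deactivates the ring so that two equivalents should stop at the 2,4-bis(iminium) stage, and water then hydrolyses both groups to aldehydes.

Step 2
Reactants: 3 diformylphloroglucinol
Product: 4 2,4,6-tris(benzyloxy)benzene-1,3-dicarbaldehyde
Conditions: BnBr (3.6 equiv), K2CO3, DMF, 60 °C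
Reagents that add atoms: benzyl bromide BrCc1ccccc1
Why: Williamson ether synthesis: K2CO3 in warm DMF also deprotonates the phenols that are hydrogen-bonded to the aldehydes, and the phenoxides are benzylated on oxygen.

Step 3
Reactants: 4 2,4,6-tris(benzyloxy)benzene-1,3-dicarbaldehyde; 5 methyl 3-oxopentanoate (2.4 equiv)
Product: 7 bis(keto ester) dimethyl 2,2'-{[2,4,6-tris(benzyloxy)-1,3-phenylene]bis(methylene)}bis(3-oxopentanoate), via bis(alkylidene keto ester) 6 (not isolated)
Conditions: Hantzsch ester (2.5 equiv), piperidine (cat.), AcOH (cat.), MeOH/THF, 55 °C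
Reagents that add atoms: none
Why: Knoevenagel condensation followed in the same pot by transfer hydrogenation from the Hantzsch ester (three-component reductive alkylation): the doubly activated alkenes of 6 should accept hydride at the benzylic carbon as they form, which keeps a second keto ester from adding, while ketones, esters and benzyl ethers are inert; the two stereocentres arise without control and are lost again in step 4.

Step 4
Reactants: 7 bis(keto ester)
Product: 8 bis(silyl enol ether) dimethyl 2,2'-{[2,4,6-tris(benzyloxy)-1,3-phenylene]bis(methylene)}bis[3-(trimethylsilyloxy)pent-2-enoate]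
Conditions: Me3SiCl (3 equiv), Et3N (3.5 equiv), toluene, 20 °C; filtration under Ar
Reagents that add atoms: chlorotrimethylsilane C[Si](C)(C)Cl
Why: Soft enolisation and O-silylation of the keto ester with Me3SiCl/Et3N, the usual first stage in making 1-alkoxy-1,3-bis(silyloxy)dienes from 2-alkyl 3-oxo esters.

Step 5
Reactants: 8 bis(silyl enol ether)
Product: 9 bis-diene 1,3,5-tris(benzyloxy)-2,4-bis{2-[methoxy(trimethylsilyloxy)methylidene]-3-(trimethylsilyloxy)pent-3-en-1-yl}benzene
Conditions: LiN(i-Pr)2 (3 equiv), THF, −78 °C; Me3SiCl, −78 → 20 °C; hexane, filtration under Ar, used crude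
Reagents that add atoms: chlorotrimethylsilane C[Si](C)(C)Cl
Why: Kinetic γ-deprotonation of each 3-silyloxy-2-enoate at the ethyl CH2 by the lithium amide and O-silylation of the dienolate, the standard second stage of bis(silyloxy)diene synthesis; the benzylic ether CH2 groups should not be attacked at −78 °C.

Step 6
Reactants: 10 1,1-dimethoxyethene
Product: 11 1,1-dimethoxyhex-1-en-3-one
Conditions: butanoyl chloride, pyridine, CH2Cl2, 0 → 20 °C; distillation, stored dry
Reagents that add atoms: butanoyl chloride CCCC(=O)Cl
Why: C-Acylation of a ketene acetal: the nucleophilic CH2 carbon attacks the acylpyridinium ion and pyridine takes up the proton and the chloride, which should give the push–pull acylketene acetal.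

Step 7
Reactants: 9 bis-diene; 11 1,1-dimethoxyhex-1-en-3-one (2.6 equiv)
Product: 13 trimer 1,1'-{[2,4,6-tris(benzyloxy)-1,3-phenylene]bis[methylene(2,4-dihydroxy-6-methoxy-5-methyl-3,1-phenylene)]}di(butan-1-one), via open-chain bis(methoxy enone) adduct 12 (not isolated)
Conditions: Me3SiOTf (0.4 equiv), CH2Cl2, −78 → −20 °C; then NaOMe, dry MeOH, −20 → 50 °C; aq. HCl work-up
Reagents that add atoms: none
Why: Proposed new method: Me3SiOTf silylates the enone oxygen of 11 to a 1-silyloxy-3,3-dimethoxyallyl cation, the methyl-bearing terminus of each diene of 9 adds to its acetal carbon and loss of MeOSiMe3 leaves the β-methoxy enone 12 (Mukaiyama–Michael addition with elimination); methoxide then removes the remaining silyl groups and the acidic C4–H of each arm, the resulting dienolate acylates the ester carbon through the carbon next to the butanoyl group, and tautomerisation should give the arene. The closest known reactions are the Lewis-acid-mediated additions of 1-alkoxy-1,3-bis(silyloxy)dienes through their terminal carbon to orthoesters and β-alkoxy enones, the Michael–Dieckmann (Staunton–Weinreb-type) annulation, and the Claisen cyclisation of 3,5,7-triketo esters to acylphloroglucinols; what is new is the acylketene acetal as two-carbon partner, which keeps one methoxy group on the ring. Each of the two rings closes in a 6-(enolexo)-exo-trig Claisen (Dieckmann-type) mode. No stereocentre survives, since the methine centres of 12 are erased on aromatisation. The step needs control of orientation, which matched polarity supplies (the diene terminus is the only strongly nucleophilic carbon and the acetal carbon of 11 the only electrophilic one), and Claisen-over-aldol closure, which the substrate supplies: aldol attack from C2 on the butanoyl carbonyl would make a quaternary carbon that cannot aromatise and is reversible, the methyl enol ether blocks pyranone formation, and the propyl CH2 is far less acidic than C4–H under methoxide.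

Step 8
Reactants: 13 trimer
Product: 14 heptabenzyl ether 1,1'-{[2,4,6-tris(benzyloxy)-1,3-phenylene]bis[methylene(2,4-bis(benzyloxy)-6-methoxy-5-methyl-3,1-phenylene)]}di(butan-1-one)
Conditions: BnBr (6 equiv), K2CO3, Bu4NI (cat.), DMF, 60 °C
Reagents that add atoms: benzyl bromide BrCc1ccccc1
Why: Williamson ether synthesis on the four phenols of the outer rings, which have no free ring carbon and in DMF should react on oxygen; it removes every acidic OH before the Friedel–Crafts step.

Step 9
Reactants: 15 (S)-2-methylbutanoic acid
Product: 16 (S)-2-methylbutanoyl chloride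
Conditions: (COCl)2, DMF (cat.), CH2Cl2, 0 → 20 °C; volatiles removed
Reagents that add atoms: oxalyl chloride O=C(Cl)C(=O)Cl
Why: Acid chloride formation with oxalyl chloride and catalytic DMF (chloroiminium catalysis) runs without base, so no ketene or enolate forms and the α-stereocentre should be kept.

Step 10
Reactants: 14 heptabenzyl ether; 16 (S)-2-methylbutanoyl chloride (1.5 equiv)
Product: 17 (S)-1-{2,4,6-tris(benzyloxy)-3,5-bis[2,6-bis(benzyloxy)-3-butanoyl-4-methoxy-5-methylbenzyl]phenyl}-2-methylbutan-1-one
Conditions: SnCl4 (3 equiv), CH2Cl2, −40 → −10 °C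
Reagents that add atoms: none
Why: Friedel–Crafts acylation at the only unsubstituted carbon of an activated ring (the central CH between two benzyloxy groups); the stereocentre is carried in unchanged from 16 because acylation at low temperature without base should outrun enolisation, and loss of a benzyl group next to a ketone would not matter since all are removed in step 11.

Step 11
Reactants: 17 acylated heptabenzyl ether
Product: 18 Agrimol B
Conditions: H2 (1 atm), Pd/C, EtOAc/MeOH, 20 °C
Reagents that add atoms: none
Why: Hydrogenolysis of the seven aryl benzyl ethers over Pd/C under neutral conditions, which should leave the hydrogen-bonded aryl ketones and the stereocentre α to the central ketone untouched.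

**Compound list**

1 | phloroglucinol (benzene-1,3,5-triol) | Oc1cc(O)cc(O)c1 | starting material
2 | bis(iminium) dichloride, N,N'-[(2,4,6-trihydroxy-1,3-phenylene)dimethylidene]bis(N-methylmethanaminium) dichloride | C[N+](C)=Cc1c(O)cc(O)c(C=[N+](C)C)c1O.[Cl-].[Cl-] | intermediate (not isolated)
3 | diformylphloroglucinol, 2,4,6-trihydroxybenzene-1,3-dicarbaldehyde | O=Cc1c(O)cc(O)c(C=O)c1O | intermediate
4 | 2,4,6-tris(benzyloxy)benzene-1,3-dicarbaldehyde | O=Cc1c(OCc2ccccc2)cc(OCc2ccccc2)c(C=O)c1OCc1ccccc1 | intermediate
5 | methyl 3-oxopentanoate | CCC(=O)CC(=O)OC | starting material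
6 | bis(alkylidene keto ester), dimethyl 2,2'-{[2,4,6-tris(benzyloxy)-1,3-phenylene]dimethylidene}bis(3-oxopentanoate), alkene isomers | CCC(=O)C(=Cc1c(OCc2ccccc2)cc(OCc2ccccc2)c(C=C(C(=O)OC)C(=O)CC)c1OCc1ccccc1)C(=O)OC | intermediate (not isolated)
7 | bis(keto ester), dimethyl 2,2'-{[2,4,6-tris(benzyloxy)-1,3-phenylene]bis(methylene)}bis(3-oxopentanoate), diastereomer mixture | CCC(=O)C(Cc1c(OCc2ccccc2)cc(OCc2ccccc2)c(CC(C(=O)OC)C(=O)CC)c1OCc1ccccc1)C(=O)OC | intermediate
8 | bis(silyl enol ether), dimethyl 2,2'-{[2,4,6-tris(benzyloxy)-1,3-phenylene]bis(methylene)}bis[3-(trimethylsilyloxy)pent-2-enoate] | CCC(O[Si](C)(C)C)=C(Cc1c(OCc2ccccc2)cc(OCc2ccccc2)c(CC(C(=O)OC)=C(CC)O[Si](C)(C)C)c1OCc1ccccc1)C(=O)OC | intermediate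
9 | bis-diene, 1,3,5-tris(benzyloxy)-2,4-bis{2-[methoxy(trimethylsilyloxy)methylidene]-3-(trimethylsilyloxy)pent-3-en-1-yl}benzene | CC=C(O[Si](C)(C)C)C(Cc1c(OCc2ccccc2)cc(OCc2ccccc2)c(CC(C(O[Si](C)(C)C)=CC)=C(OC)O[Si](C)(C)C)c1OCc1ccccc1)=C(OC)O[Si](C)(C)C | intermediate
10 | 1,1-dimethoxyethene | C=C(OC)OC | starting material
11 | 1,1-dimethoxyhex-1-en-3-one | CCCC(=O)C=C(OC)OC | intermediate
12 | open-chain bis(methoxy enone) adduct, dimethyl 2,2'-{[2,4,6-tris(benzyloxy)-1,3-phenylene]bis(methylene)}bis(5-methoxy-4-methyl-3,7-dioxodec-5-enoate) | CCCC(=O)C=C(OC)C(C)C(=O)C(Cc1c(OCc2ccccc2)cc(OCc2ccccc2)c(CC(C(=O)OC)C(=O)C(C)C(OC)=CC(=O)CCC)c1OCc1ccccc1)C(=O)OC | intermediate (not isolated)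
13 | trimer with free central CH, 1,1'-{[2,4,6-tris(benzyloxy)-1,3-phenylene]bis[methylene(2,4-dihydroxy-6-methoxy-5-methyl-3,1-phenylene)]}di(butan-1-one) | CCCC(=O)c1c(O)c(Cc2c(OCc3ccccc3)cc(OCc3ccccc3)c(Cc3c(O)c(C)c(OC)c(C(=O)CCC)c3O)c2OCc2ccccc2)c(O)c(C)c1OC | intermediate
14 | heptabenzyl ether, 1,1'-{[2,4,6-tris(benzyloxy)-1,3-phenylene]bis[methylene(2,4-bis(benzyloxy)-6-methoxy-5-methyl-3,1-phenylene)]}di(butan-1-one) | CCCC(=O)c1c(OCc2ccccc2)c(Cc2c(OCc3ccccc3)cc(OCc3ccccc3)c(Cc3c(OCc4ccccc4)c(C)c(OC)c(C(=O)CCC)c3OCc3ccccc3)c2OCc2ccccc2)c(OCc2ccccc2)c(C)c1OC | intermediate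
15 | (S)-2-methylbutanoic acid | CC[C@H](C)C(=O)O | starting material
16 | (S)-2-methylbutanoyl chloride | CC[C@H](C)C(=O)Cl | intermediate
17 | (S)-1-{2,4,6-tris(benzyloxy)-3,5-bis[2,6-bis(benzyloxy)-3-butanoyl-4-methoxy-5-methylbenzyl]phenyl}-2-methylbutan-1-one | CCCC(=O)c1c(OCc2ccccc2)c(Cc2c(OCc3ccccc3)c(C(=O)[C@@H](C)CC)c(OCc3ccccc3)c(Cc3c(OCc4ccccc4)c(C)c(OC)c(C(=O)CCC)c3OCc3ccccc3)c2OCc2ccccc2)c(OCc2ccccc2)c(C)c1OC | intermediate
18 | Agrimol B, (S)-1-{3,5-bis[3-butanoyl-2,6-dihydroxy-4-methoxy-5-methylbenzyl]-2,4,6-trihydroxyphenyl}-2-methylbutan-1-one | CCCC(=O)c1c(O)c(Cc2c(O)c(Cc3c(O)c(C)c(OC)c(C(=O)CCC)c3O)c(O)c(C(=O)[C@@H](C)CC)c2O)c(O)c(C)c1OC | target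

**Step count and risks**

Total steps: 11. Longest linear sequence: 9 steps (1, 2, 3, 4, 5, 7, 8, 10, 11); steps 6 and 9 are side branches.

Steps most likely to fail:

1. Step 7 (the proposed new method). The donor-stabilised acetal carbon may capture the hindered diene termini too slowly, so that the dienes are desilylated first. The open-chain adduct may also close the wrong way, by aldol attack on a ketone or by O-cyclisation after hydrolysis of the enol ether, instead of by Claisen acylation. The fallback uses known chemistry, sets out from 1 and 16 and rejoins the route at 18: the outer rings are brought in as finished arenes and joined through methylene bridges, the classical way to oligomeric acylphloroglucinols. Phloroglucinol 1 would be C-acylated with 16 (AlCl3, CH2Cl2/PhNO2) to (S)-2-methyl-1-(2,4,6-trihydroxyphenyl)butan-1-one F1. Pseudoaspidinol, 1-(4,6-dihydroxy-2-methoxy-3-methylphenyl)butan-1-one F2, would be made by Friedel–Crafts butanoylation of 5-methoxy-4-methylbenzene-1,3-diol and separation from its regioisomer. A Mannich reaction (aqueous formaldehyde, dimethylamine, EtOH) at its single free ring carbon would give 1-{3-[(dimethylamino)methyl]-2,4-dihydroxy-6-methoxy-5-methylphenyl}butan-1-one F3. Heating F1 with two equivalents of F3 in dioxane would release the o-quinone methide, which the two free ring carbons of F1 should trap to give 18 directly.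

2. Step 10. Under the Lewis acid the diarylmethane bridges may be cleaved by ipso attack or protonation, liberated benzyl cations may alkylate the same free position, and steric shielding by the two flanking benzyloxy groups may slow the acylation enough for the acid chloride to racemise. The fallback sets out from 13 and rejoins the route at 18, so steps 8 and 11 are not needed. Hydrogenolysis of the three benzyl ethers of 13 (H2, Pd/C) would give the heptaphenol 1,1'-{(2,4,6-trihydroxy-1,3-phenylene)bis[methylene(2,4-dihydroxy-6-methoxy-5-methyl-3,1-phenylene)]}di(butan-1-one) F4, whose central dialkylphloroglucinol ring holds the only free ring CH. Classical C-acylation of this free phenol with 16 (AlCl3, CH2Cl2/PhNO2, 0 → 20 °C, with Fries-type migration of any O-acyl group) should then give 18.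

3. Step 3. Hydride transfer from the dihydropyridine to the hindered, donor-substituted alkylidene keto ester may be slower than Michael addition of a second keto ester, so that the condensation product is diverted. The fallback sets out from 4 and rejoins the route at 7. The same one-pot reductive alkylation with Meldrum's acid, whose alkylidene derivatives are far stronger hydride acceptors, would give 5,5'-{[2,4,6-tris(benzyloxy)-1,3-phenylene]bis(methylene)}bis(2,2-dimethyl-1,3-dioxane-4,6-dione) F5. Methanolysis with decarboxylation (MeOH, pyridine, reflux) would give dimethyl 3,3'-[2,4,6-tris(benzyloxy)-1,3-phenylene]dipropanoate F6. Twofold crossed Claisen acylation of its lithium enolates with propanoyl chloride (LiN(i-Pr)2 in excess, THF, −78 °C) should then give 7.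

**Further compounds**

F1 | step 7 | (S)-2-methyl-1-(2,4,6-trihydroxyphenyl)butan-1-one | CC[C@H](C)C(=O)c1c(O)cc(O)cc1O
F2 | step 7 | pseudoaspidinol, 1-(4,6-dihydroxy-2-methoxy-3-methylphenyl)butan-1-one | CCCC(=O)c1c(O)cc(O)c(C)c1OC
F3 | step 7 | 1-{3-[(dimethylamino)methyl]-2,4-dihydroxy-6-methoxy-5-methylphenyl}butan-1-one | CCCC(=O)c1c(O)c(CN(C)C)c(O)c(C)c1OC
F4 | step 10 | 1,1'-{(2,4,6-trihydroxy-1,3-phenylene)bis[methylene(2,4-dihydroxy-6-methoxy-5-methyl-3,1-phenylene)]}di(butan-1-one) | CCCC(=O)c1c(O)c(Cc2c(O)cc(O)c(Cc3c(O)c(C)c(OC)c(C(=O)CCC)c3O)c2O)c(O)c(C)c1OC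
F5 | step 3 | 5,5'-{[2,4,6-tris(benzyloxy)-1,3-phenylene]bis(methylene)}bis(2,2-dimethyl-1,3-dioxane-4,6-dione) | CC1(C)OC(=O)C(Cc2c(OCc3ccccc3)cc(OCc3ccccc3)c(CC3C(=O)OC(C)(C)OC3=O)c2OCc2ccccc2)C(=O)O1
F6 | step 3 | dimethyl 3,3'-[2,4,6-tris(benzyloxy)-1,3-phenylene]dipropanoate | COC(=O)CCc1c(OCc2ccccc2)cc(OCc2ccccc2)c(CCC(=O)OC)c1OCc1ccccc1
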